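# Proposed synthesis of (R)-8-[1-(4-hydroxy-3,5-dimethoxyphenyl)ethyl]isorhamnetin through a three-component aryne coupling

## The problem

The target is a flavonol (rings A, C and B of 3,5,7,4'-tetrahydroxy-3'-methoxyflavone) that carries a 1-(4-hydroxy-3,5-dimethoxyphenyl)ethyl group at C8. Ring A is a phloroglucinol nucleus with five of its six carbons substituted, so O1, O5 and O7 must be told apart. A late alkylation of a 5,7-dihydroxyflavonol would not choose between C6 and C8.

The only stereocenter is the doubly benzylic methine Cα, of R configuration. No second stereocenter is present to relay or correct it, so it must be set by a chiral reagent and carried unchanged to the end.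

This methine sits on a ring with oxygen donors ortho and para to C8. Until ring A carries the C4 carbonyl group, strong Brønsted or Lewis acids can protonate C8 and expel the 1-arylethyl cation (retro-Friedel–Crafts). That would racemise or remove the side chain. The same acids endanger the protecting groups whose pattern marks which oxygen becomes O1.

Three aryl methyl ethers must survive while five hydroxyl groups are set free. This points to benzyl ethers and a final hydrogenolysis that spares the C2=C3 bond. The free flavonol is sensitive to air in base and should appear last.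

The feature that opens the route is on ring A: C8 (aryl–C) and C8a (aryl–O) are neighbours, and C7 next to C8 bears oxygen. This is the pattern left when the oxygen and carbon of a carbonyl group add across an aryne C8≡C8a that is polarised by an alkoxy group at C7. Cα has the oxidation level of an aldehyde carbon plus one methyl group. An aryne, an aromatic aldehyde and a methyl nucleophile therefore account for the C8a–O, C8–Cα and Cα–CH3 bonds.

## Retrosynthesis

**Target 21 from flavonol ether 20.** The four O–benzyl bonds are cut. Benzyl is preferred to methyl, which could not be distinguished from the three methoxy groups. It is preferred to acetal or silyl groups, which would not survive the organolithium, fluoride, Grignard and alkaline peroxide steps, or would need acid for removal. The forward step is a hydrogenolysis that must leave the chromone double bond alone.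

**Flavonol 20 from acetophenone 17 and 4-(benzyloxy)-3-methoxybenzaldehyde 18.** Ring C is opened at O1–C2, C2–C3 and C3–OH. The forward reaction is a Claisen–Schmidt condensation to chalcone 19 followed in the same flask by Algar–Flynn–Oyamada oxidation.
- The neighbouring options are an ω-alkoxyketone with Baker–Venkataraman rearrangement, or a flavone with later oxidation at C3. Both are more reliable for 5-oxygenated flavonols but cost one to three further steps.
- Compound 17 has a single free phenol, the one beside the side chain, so ring C can only close toward the 8-substituted flavonol.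
- The forward reaction must close at the β-carbon (six-membered ring) and not at the α-carbon (aurone).

**Acetophenone 17 from phenol 14 through aldehyde 15 and carbinol 16.** The aryl–acyl bond C4a–C4 is cut.
- A Friedel–Crafts or Fries acylation would do this in one step. It would, however, expose 14 to Lewis acid at the stage where the side chain is most easily lost. It could also cleave the benzyl ether ortho to the new carbonyl, which would erase the difference between O1 and O5.
- The proposal is a magnesium-phenoxide-directed ortho-formylation (14 to 15), methyl Grignard addition (15 to 16) and oxidation (16 to 17). These are three mild operations, and the formylation is specific for the one free position ortho to the hydroxyl group.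

**Phenol 14 from silylaryl triflate 7, aldehyde 9 and dimethylzinc 10.** Three bonds are cut at once: aryl C8a–O, C8–Cα and Cα–CH3. The forward step passes through aryne 11, benzoxete 12 and ortho-quinone methide 13.
- Against an alkylation of a phloroglucinol derivative with a benzylic electrophile, this cut fixes the position of the side chain relative to the free hydroxyl group by construction. It also reduces the stereochemical problem to face selection on one planar carbon.
- The precursors are an achiral aryne precursor, a benzaldehyde and a commodity organometallic.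
- The forward reaction must control where the aryne is attacked, which face of 13 receives methyl, and the competition between 13 and free 9 for the zinc reagent.

**Triflate 7 from 3,5-bis(benzyloxy)phenol 1; aldehyde 9 from syringaldehyde 8.** The C–Si and O–S bonds of 7 are cut. The carbamate 2 directs lithiation to the carbon between the carbamate and a benzyloxy group (to give 5). Mild cleavage to silylphenol 6 and triflation in the same flask then give 7. Aldehyde 9 is the benzyl ether of 8.

## Roads not taken

**Alternative 1:** Ring C is cut at C4a–C4 and O1–C2.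
- *Forward step.* The aryl propargyl ether A2, made from phenol 14 and a 1-arylpropargyl alcohol, is heated. A Claisen shift to the free ortho carbon, a 1,5-hydrogen shift and an oxa-6π electrocyclisation give the 2-aryl-2H-chromene A1.
- *Merits.* The C4a–C4 bond forms under neutral, thermal conditions at the only free ortho position. Ring B arrives in the same step. Three steps are saved against the formylation, Grignard addition and oxidation of the chosen plan. In this respect the alternative is better.
- *Weak points.* It does not create the stereocenter; it needs 14 or an equivalent, so it is an alternative endgame only. A2 is a secondary, doubly activated propargylic aryl ether. It is hard to make from an electron-rich phenol without C-alkylation, and it ionises easily. A1 must still be raised by two oxidation levels at C4 and hydroxylated at C3, and flav-3-enes are sensitive to acid and air.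
- *Comparison.* The chosen plan spends more steps on the C4a–C4 bond. Against this it reaches the flavonol oxidation level directly in the ring-closing step.

**Alternative 2:** Ring A is cut at C8–C8a, C6–C7 and C4a–C8a.
- *Forward step.* A Danheiser benzannulation: 3-(benzyloxy)cyclobutenone A5 opens on heating to a vinylketene, which combines with the chiral siloxyalkyne A4 to give phenol A3.
- *Merits.* The ring is built with its three oxygens differentiated and the free hydroxyl group beside the side chain, so no question of aryne regiochemistry arises. The stereocenter comes from an enantiopure 2-arylpropanoic acid derivative made by established methods and is not touched in the annulation. In stereochemical reliability this road is better than the chosen plan.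
- *Weak points.* A4 needs a homologation of an ester to an ynolate and silylation, under strongly basic conditions at an enolisable benzylic stereocenter. A5 is not an off-the-shelf compound. The annulation must tolerate a branched substituent at the crowded position between two oxygens. A3 still needs the same ring-C sequence, and a third kind of protecting group must be handled.
- *Comparison.* The chosen plan joins three simple components and sets the stereocenter in one operation, and is several steps shorter. It must set against the proven stereochemistry of this road the uncertainty of a new enantioselective step.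

**Alternative 3:** Ring C is cut at C8a–O1, C4a–C4 and O1–C2.
- *Forward step.* Fluoride releases the C4a–C8a aryne from A7. The arylpropiolic acid A8 adds through its carboxyl oxygen, the aryl anion takes the acyl group, and the phenoxide closes by conjugate addition to flavone A6.
- *Merits.* Ring C and ring B are attached in one step. Addition of carboxylic acids to arynes with acyl transfer is a known reaction type, so the step itself is better precedented than the key step proposed here.
- *Weak points.* A7 is a hexasubstituted benzene that already contains the stereocenter. It would be made from 14 by a second silylation and triflation sequence, so the stereochemical problem is untouched. The aryne is flanked on one side by a benzyloxy group and on the other by the bulky 1-arylethyl group. The oxygen nucleophile must attack the carbon next to that bulky group, where electronic preference and steric hindrance point in opposite directions. A6 still lacks the 3-hydroxyl group.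
- *Comparison.* This road closes ring C more economically. The chosen plan uses the aryne where it is unhindered and electronically unambiguous, and uses it to solve the stereocenter.

Key step: step 5

**Assumptions.**
- Compounds 1, 8, 10 and 18 are bought.
- The sense of induction of the amino alcohol in step 5 cannot be derived from precedent. The two enantiomers of 3-exo-morpholinoisoborneol, MIB, are equally available, and the first experiment is to establish which is used.
- Quinone methide 13 is drawn as the E isomer expected from outward rotation of the aryl group during ring opening.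

## Route

Step 1
Reactants: 1 3,5-bis(benzyloxy)phenol
Product: 2 3,5-bis(benzyloxy)phenyl N-(propan-2-yl)carbamate
Conditions: i-PrNCO, Et3N (cat.), CH2Cl2, rt
Reagents that add atoms: isopropyl isocyanate, CC(C)N=C=O
Why: Base-catalysed addition of a phenol to an isocyanate (carbamoylation); the N–H carbamate is chosen because it directs ortho-lithiation strongly and is later cleaved under mild base.

Step 2
Reactants: 2 3,5-bis(benzyloxy)phenyl N-(propan-2-yl)carbamate
Product: 5 3,5-bis(benzyloxy)-2-(trimethylsilyl)phenyl N-(propan-2-yl)carbamate, via N-silyl carbamate 3 (not isolated), via N-silyl C-silyl carbamate 4 (not isolated)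
Conditions: TBSOTf, TMEDA, Et2O, 0 °C → rt; n-BuLi, TMEDA, −78 °C; TMSCl, −78 °C → rt; cold aq. NaHSO4
Reagents that add atoms: chlorotrimethylsilane, C[Si](C)(C)Cl
Why: Directed ortho-metalation: after the N–H is masked as its silyl derivative 3, the carbamate directs lithiation to the carbon between itself and a benzyloxy group (the two such positions are equivalent) and not to the carbon flanked only by two ethers. Silylation gives 4, and the N-silyl group is lost on mild acidic work-up.

Step 3
Reactants: 5 3,5-bis(benzyloxy)-2-(trimethylsilyl)phenyl N-(propan-2-yl)carbamate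
Product: 7 3,5-bis(benzyloxy)-2-(trimethylsilyl)phenyl trifluoromethanesulfonate, via silylphenol 6 (not isolated)
Conditions: DBU, Et2NH, MeCN, 40 °C; then PhNTf2, rt
Reagents that add atoms: N-phenylbis(trifluoromethanesulfonimide), O=S(=O)(N(c1ccccc1)S(=O)(=O)C(F)(F)F)C(F)(F)F
Why: Base-induced elimination of the N–H carbamate gives the phenoxide of 6 and isopropyl isocyanate, which diethylamine traps as a urea; the phenoxide is triflated in the same flask. The electron-rich silylphenol, which is prone to protodesilylation, is therefore never isolated.

Step 4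
Reactants: 8 syringaldehyde
Product: 9 4-(benzyloxy)-3,5-dimethoxybenzaldehyde
Conditions: BnBr, K2CO3, DMF, 60 °C
Reagents that add atoms: benzyl bromide, BrCc1ccccc1
Why: Williamson ether synthesis on a phenoxide; the benzyl group matches the other phenol protecting groups and leaves with them in the last step.

Step 5
Reactants: 7 3,5-bis(benzyloxy)-2-(trimethylsilyl)phenyl trifluoromethanesulfonate; 9 4-(benzyloxy)-3,5-dimethoxybenzaldehyde; 10 dimethylzinc
Product: 14 3,5-bis(benzyloxy)-2-[(1R)-1-(4-benzyloxy-3,5-dimethoxyphenyl)ethyl]phenol, via aryne 11 (not isolated), via benzoxete 12 (not isolated), via ortho-quinone methide 13 (not isolated)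
Conditions: MIB (1.2 equiv, one enantiomer, chosen to give (R)-14), Me2Zn (4 equiv), 9 (2 equiv), CsF (3 equiv), 18-crown-6, toluene/THF, 0 °C → rt, slow addition of 7; aq. NH4Cl
Reagents that add atoms: none
Why: Proposed new method: fluoride strips the silyl group of 7 and triflate leaves, giving aryne 11; the carbonyl oxygen of 9 attacks the aryne carbon remote from the neighbouring benzyloxy group, the aryl anion so formed closes onto the oxocarbenium carbon to give benzoxete 12 (stepwise [2+2]), and 4π-electrocyclic ring opening gives ortho-quinone methide 13. The methylzinc amino alkoxide made from 10 and the ligand binds the strongly Lewis-basic oxygen of 13 and passes a methyl group to the exocyclic carbon through a six-membered cyclic transition state (Zn–O=C–C=C···CH3), which rearomatises the ring to a zinc phenoxide that gives 14 on work-up. The closest known reaction types are fluoride-triggered aryne insertion into the C=O bond of formamides with capture of the resulting quinone methide by dialkylzincs, the aryne–aldehyde [2+2] and ring-opening route to quinone methides, and catalytic enantioselective 1,4-additions to ortho-quinone methides; an aldehyde-derived quinone methide has not been combined with an enantioselective methyl transfer from zinc. No ring of 14 is formed in this step; the four-membered ring of 12 is transient, closed by 4-exo attack of the aryl anion and opened again. The single new stereocenter is set by reagent control: the chiral ligand on zinc shields one face of the planar methide carbon, and the substrate has no stereocenter that could help or interfere. Regioselective aryne capture is needed and is secured by the benzyloxy group flanking the triple bond, which polarises the aryne so that the nucleophilic oxygen adds at the distal carbon; the second benzyloxy group lies meta to that carbon and does not oppose it. Face selectivity requires one geometry of 13 and a ligand-bound methyl donor; the stoichiometric ligand is meant to ensure that every molecule of 13 meets chiral zinc, and ligand acceleration should keep transfer from free Me2Zn slow. Chemoselectivity requires that 13 is methylated faster than free 9 and faster than it is captured by a second aryne; the high electrophilicity of 13, the sluggishness of Me2Zn toward an electron-rich aldehyde at 0 °C, the excess of 9 and 10 and the slow addition of 7 are meant to secure this.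

Step 6
Reactants: 14 3,5-bis(benzyloxy)-2-[(1R)-1-(4-benzyloxy-3,5-dimethoxyphenyl)ethyl]phenol
Product: 15 4,6-bis(benzyloxy)-3-[(1R)-1-(4-benzyloxy-3,5-dimethoxyphenyl)ethyl]-2-hydroxybenzaldehyde
Conditions: MgCl2, Et3N, (CH2O)n, MeCN, reflux
Reagents that add atoms: paraformaldehyde (as formaldehyde), C=O
Why: Magnesium-mediated ortho-formylation of a phenol (Casnati–Skattebøl): the magnesium phenoxide delivers formaldehyde to the only free ortho carbon, and the hydroxymethyl intermediate is oxidised by a second formaldehyde through hydride transfer. No strong acid is present, so the benzyl ethers and the benzylic stereocenter should be untouched.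

Step 7
Reactants: 15 4,6-bis(benzyloxy)-3-[(1R)-1-(4-benzyloxy-3,5-dimethoxyphenyl)ethyl]-2-hydroxybenzaldehyde
Product: 16 3,5-bis(benzyloxy)-2-[(1R)-1-(4-benzyloxy-3,5-dimethoxyphenyl)ethyl]-6-(1-hydroxyethyl)phenol
Conditions: MeMgBr (3 equiv), THF, 0 °C; cold aq. NH4Cl; crude used at once
Reagents that add atoms: methylmagnesium bromide, C[Mg]Br
Why: Grignard addition to the aldehyde after deprotonation of the phenol by the first equivalent; the new carbinol center forms as both epimers, which is of no consequence because it is oxidised in the next step.

Step 8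
Reactants: 16 3,5-bis(benzyloxy)-2-[(1R)-1-(4-benzyloxy-3,5-dimethoxyphenyl)ethyl]-6-(1-hydroxyethyl)phenol
Product: 17 1-{4,6-bis(benzyloxy)-3-[(1R)-1-(4-benzyloxy-3,5-dimethoxyphenyl)ethyl]-2-hydroxyphenyl}ethan-1-one
Conditions: MnO2, CH2Cl2, rt
Reagents that add atoms: none
Why: Oxidation of a benzylic alcohol by MnO2 under neutral, heterogeneous conditions; the product is a hydrogen-bonded ortho-hydroxyacetophenone whose carbonyl group makes ring A far less prone to acid-induced loss of the side chain.

Step 9
Reactants: 17 1-{4,6-bis(benzyloxy)-3-[(1R)-1-(4-benzyloxy-3,5-dimethoxyphenyl)ethyl]-2-hydroxyphenyl}ethan-1-one; 18 4-(benzyloxy)-3-methoxybenzaldehyde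
Product: 20 5,7-bis(benzyloxy)-2-[4-(benzyloxy)-3-methoxyphenyl]-8-[(1R)-1-(4-benzyloxy-3,5-dimethoxyphenyl)ethyl]-3-hydroxy-4H-chromen-4-one, via chalcone 19 (not isolated)
Conditions: KOH, EtOH/THF, rt; then 30% H2O2, 0 °C → rt
Reagents that add atoms: hydrogen peroxide, OO
Why: Claisen–Schmidt condensation gives chalcone 19, and Algar–Flynn–Oyamada oxidation with alkaline hydrogen peroxide closes ring C through the phenoxide at the β-carbon and oxidises the dihydroflavonol to the flavonol. The only free phenol lies beside the side chain, so closure can only give the 8-substituted isomer. The benzylic methine is meta to the carbonyl-bearing carbon and not acidic enough to epimerise in base.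

Step 10
Reactants: 20 5,7-bis(benzyloxy)-2-[4-(benzyloxy)-3-methoxyphenyl]-8-[(1R)-1-(4-benzyloxy-3,5-dimethoxyphenyl)ethyl]-3-hydroxy-4H-chromen-4-one
Product: 21 3,5,7-trihydroxy-2-(4-hydroxy-3-methoxyphenyl)-8-[(1R)-1-(4-hydroxy-3,5-dimethoxyphenyl)ethyl]-4H-chromen-4-one
Conditions: H2 (1 atm), Pd/C, THF/MeOH, rt
Reagents that add atoms: none
Why: Hydrogenolysis of four benzyl ethers over Pd/C; the methyl ethers, the chromone double bond and the stereocenter (which carries no benzylic heteroatom) should be untouched under these mild conditions.

## Compound list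

1 | 3,5-bis(benzyloxy)phenol | Oc1cc(OCc2ccccc2)cc(OCc2ccccc2)c1 | starting material
2 | 3,5-bis(benzyloxy)phenyl N-(propan-2-yl)carbamate | CC(C)NC(=O)Oc1cc(OCc2ccccc2)cc(OCc2ccccc2)c1 | intermediate
3 | 3,5-bis(benzyloxy)phenyl N-[tert-butyl(dimethyl)silyl]-N-(propan-2-yl)carbamate | CC(C)N(C(=O)Oc1cc(OCc2ccccc2)cc(OCc2ccccc2)c1)[Si](C)(C)C(C)(C)C | intermediate
4 | 3,5-bis(benzyloxy)-2-(trimethylsilyl)phenyl N-[tert-butyl(dimethyl)silyl]-N-(propan-2-yl)carbamate | CC(C)N(C(=O)Oc1cc(OCc2ccccc2)cc(OCc2ccccc2)c1[Si](C)(C)C)[Si](C)(C)C(C)(C)C | intermediate
5 | 3,5-bis(benzyloxy)-2-(trimethylsilyl)phenyl N-(propan-2-yl)carbamate | CC(C)NC(=O)Oc1cc(OCc2ccccc2)cc(OCc2ccccc2)c1[Si](C)(C)C | intermediate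
6 | 3,5-bis(benzyloxy)-2-(trimethylsilyl)phenol | C[Si](C)(C)c1c(O)cc(OCc2ccccc2)cc1OCc1ccccc1 | intermediate
7 | 3,5-bis(benzyloxy)-2-(trimethylsilyl)phenyl trifluoromethanesulfonate | C[Si](C)(C)c1c(OS(=O)(=O)C(F)(F)F)cc(OCc2ccccc2)cc1OCc1ccccc1 | intermediate
8 | syringaldehyde (4-hydroxy-3,5-dimethoxybenzaldehyde) | COc1cc(C=O)cc(OC)c1O | starting material
9 | 4-(benzyloxy)-3,5-dimethoxybenzaldehyde | COc1cc(C=O)cc(OC)c1OCc1ccccc1 | intermediate
10 | dimethylzinc | C[Zn]C | starting material
11 | 3,5-bis(benzyloxy)benzyne (1,2-didehydro-3,5-bis(benzyloxy)benzene) | C1#CC(OCc2ccccc2)=CC(OCc2ccccc2)=C1 | intermediate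
12 | 3,5-bis(benzyloxy)-2-[4-(benzyloxy)-3,5-dimethoxyphenyl]-2H-1-benzoxete, racemic | COc1cc(C2Oc3cc(OCc4ccccc4)cc(OCc4ccccc4)c32)cc(OC)c1OCc1ccccc1 | intermediate
13 | (6E)-3,5-bis(benzyloxy)-6-{[4-(benzyloxy)-3,5-dimethoxyphenyl]methylidene}cyclohexa-2,4-dien-1-one | COc1cc(/C=C2/C(=O)C=C(OCc3ccccc3)C=C2OCc2ccccc2)cc(OC)c1OCc1ccccc1 | intermediate
14 | 3,5-bis(benzyloxy)-2-[(1R)-1-(4-benzyloxy-3,5-dimethoxyphenyl)ethyl]phenol | Oc1cc(OCc2ccccc2)cc(OCc2ccccc2)c1[C@H](C)c1cc(OC)c(OCc2ccccc2)c(OC)c1 | intermediate
15 | 4,6-bis(benzyloxy)-3-[(1R)-1-(4-benzyloxy-3,5-dimethoxyphenyl)ethyl]-2-hydroxybenzaldehyde | O=Cc1c(OCc2ccccc2)cc(OCc2ccccc2)c([C@H](C)c2cc(OC)c(OCc3ccccc3)c(OC)c2)c1O | intermediate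
16 | 3,5-bis(benzyloxy)-2-[(1R)-1-(4-benzyloxy-3,5-dimethoxyphenyl)ethyl]-6-(1-hydroxyethyl)phenol, both epimers at the carbinol carbon | CC(O)c1c(OCc2ccccc2)cc(OCc2ccccc2)c([C@H](C)c2cc(OC)c(OCc3ccccc3)c(OC)c2)c1O | intermediate
17 | 1-{4,6-bis(benzyloxy)-3-[(1R)-1-(4-benzyloxy-3,5-dimethoxyphenyl)ethyl]-2-hydroxyphenyl}ethan-1-one | CC(=O)c1c(OCc2ccccc2)cc(OCc2ccccc2)c([C@H](C)c2cc(OC)c(OCc3ccccc3)c(OC)c2)c1O | intermediate
18 | 4-(benzyloxy)-3-methoxybenzaldehyde | COc1cc(C=O)ccc1OCc1ccccc1 | starting material
19 | (2E)-1-{4,6-bis(benzyloxy)-3-[(1R)-1-(4-benzyloxy-3,5-dimethoxyphenyl)ethyl]-2-hydroxyphenyl}-3-[4-(benzyloxy)-3-methoxyphenyl]prop-2-en-1-one | COc1cc(/C=C/C(=O)c2c(OCc3ccccc3)cc(OCc3ccccc3)c([C@H](C)c3cc(OC)c(OCc4ccccc4)c(OC)c3)c2O)ccc1OCc1ccccc1 | intermediate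
20 | 5,7-bis(benzyloxy)-2-[4-(benzyloxy)-3-methoxyphenyl]-8-[(1R)-1-(4-benzyloxy-3,5-dimethoxyphenyl)ethyl]-3-hydroxy-4H-chromen-4-one | COc1cc(-c2oc3c([C@H](C)c4cc(OC)c(OCc5ccccc5)c(OC)c4)c(OCc4ccccc4)cc(OCc4ccccc4)c3c(=O)c2O)ccc1OCc1ccccc1 | intermediate
21 | 3,5,7-trihydroxy-2-(4-hydroxy-3-methoxyphenyl)-8-[(1R)-1-(4-hydroxy-3,5-dimethoxyphenyl)ethyl]-4H-chromen-4-one | COc1cc(-c2oc3c([C@H](C)c4cc(OC)c(O)c(OC)c4)c(O)cc(O)c3c(=O)c2O)ccc1O | target

## Step count and risk

Total step count: 10. Longest linear sequence: 9 (steps 1 to 3 and 5 to 10).

**Step 5 (key step).**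
- *What may go wrong.* The most likely failure is erosion of enantioselectivity, through methyl transfer from zinc that is not bound to the ligand, or through reaction of both geometrical isomers of the quinone methide. Next in likelihood are consumption of the aldehyde by ligand-accelerated 1,2-methylation and capture of the quinone methide by a second aryne. These arise because the amino alkoxide that activates the quinone methide also activates aldehydes, and because the quinone methide is short-lived.
- *Fallback (known reaction types only).* The fallback sets out from 9 and 7 and returns at 14. Aldehyde 9 is oxidised (NaClO2, NaH2PO4, 2-methylbut-2-ene) to 4-(benzyloxy)-3,5-dimethoxybenzoic acid F1. Aryne 11, released from 7 with CsF in hot THF, adds this acid through oxygen with transfer of the acyl group to carbon. The same alkoxy-directed regiochemistry as in step 5 should give [2,4-bis(benzyloxy)-6-hydroxyphenyl][4-(benzyloxy)-3,5-dimethoxyphenyl]methanone F2. Excess MeLi converts the ketone into racemic 3,5-bis(benzyloxy)-2-[1-(4-benzyloxy-3,5-dimethoxyphenyl)-1-hydroxyethyl]phenol F3. A BINOL-derived chiral phosphoric acid with a Hantzsch ester then dehydrates F3 to the methyl-bearing ortho-quinone methide and delivers hydride to one face. This is an established enantioselective transfer hydrogenation for ortho-hydroxy-1,1-diaryl systems and should give 14.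

**Step 2.**
- *What may go wrong.* Deprotonation at a benzylic ether carbon, followed by Wittig rearrangement, or lithiation between the two ethers may compete with the carbamate-directed lithiation. Protodesilylation of the electron-rich arylsilane may occur on acidic work-up.
- *Fallback.* Deprotonation is replaced by halogen–metal exchange; the fallback sets out from 1 and returns at 7. Bromination of 1 with NBS at low temperature gives 2-bromo-3,5-bis(benzyloxy)phenol F4, which is separated from the 4-bromo isomer. Silylation with HMDS gives [3,5-bis(benzyloxy)-2-bromophenoxy](trimethyl)silane F5. n-BuLi at −78 °C effects bromine–lithium exchange and the oxygen-to-carbon silyl shift (retro-Brook) to the lithium salt of 6, which is triflated with Tf2O to 7.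

**Step 7.**
- *What may go wrong.* Ionisation of the ortho-hydroxybenzylic carbinol during work-up, with loss of water to a quinone methide that oligomerises or tautomerises. The ring bears three oxygen donors that stabilise the benzylic cation.
- *Fallback.* The carbinol is avoided altogether; the fallback sets out from 14 and returns at 17. Phenol 14 is protected (MOMCl, i-Pr2NEt) as 1,5-bis(benzyloxy)-2-[(1R)-1-(4-benzyloxy-3,5-dimethoxyphenyl)ethyl]-3-(methoxymethoxy)benzene F6. Lithiation (n-BuLi, TMEDA) at the ring carbon between the acetal and the benzyloxy group, then acylation with N-methoxy-N-methylacetamide, gives 1-{4,6-bis(benzyloxy)-3-[(1R)-1-(4-benzyloxy-3,5-dimethoxyphenyl)ethyl]-2-(methoxymethoxy)phenyl}ethan-1-one F7. The acetal, now ortho to a carbonyl group on a deactivated ring, is removed with dilute HCl in MeOH to give 17.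

**Step 9.**
- *What may go wrong.* Closure at the α-carbon to an aurone instead of at the β-carbon. The benzyloxy group ortho to the carbonyl twists the enone out of the plane of ring A, which is known to favour the five-membered mode.
- *Fallback.* Ring closure is separated from oxidation at C3; the fallback sets out from 19, isolated after the condensation, and returns at 20. Oxidative cyclisation with catalytic I2 in DMSO at 120 °C gives 5,7-bis(benzyloxy)-2-[4-(benzyloxy)-3-methoxyphenyl]-8-[(1R)-1-(4-benzyloxy-3,5-dimethoxyphenyl)ethyl]-4H-chromen-4-one F8, the same compound as A6. Dimethyldioxirane converts it into 5,7-bis(benzyloxy)-2-[4-(benzyloxy)-3-methoxyphenyl]-8-[(1R)-1-(4-benzyloxy-3,5-dimethoxyphenyl)ethyl]-2,3-epoxy-2,3-dihydro-4H-chromen-4-one F9. A trace of TsOH opens the epoxide to 20.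

## Further compounds

F1 | step 5 | 4-(benzyloxy)-3,5-dimethoxybenzoic acid | COc1cc(C(=O)O)cc(OC)c1OCc1ccccc1
F2 | step 5 | [2,4-bis(benzyloxy)-6-hydroxyphenyl][4-(benzyloxy)-3,5-dimethoxyphenyl]methanone | COc1cc(C(=O)c2c(O)cc(OCc3ccccc3)cc2OCc2ccccc2)cc(OC)c1OCc1ccccc1
F3 | step 5 | 3,5-bis(benzyloxy)-2-[1-(4-benzyloxy-3,5-dimethoxyphenyl)-1-hydroxyethyl]phenol, racemic | COc1cc(C(C)(O)c2c(O)cc(OCc3ccccc3)cc2OCc2ccccc2)cc(OC)c1OCc1ccccc1
F4 | step 2 | 2-bromo-3,5-bis(benzyloxy)phenol | Oc1cc(OCc2ccccc2)cc(OCc2ccccc2)c1Br
F5 | step 2 | [3,5-bis(benzyloxy)-2-bromophenoxy](trimethyl)silane | C[Si](C)(C)Oc1cc(OCc2ccccc2)cc(OCc2ccccc2)c1Br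
F6 | step 7 | 1,5-bis(benzyloxy)-2-[(1R)-1-(4-benzyloxy-3,5-dimethoxyphenyl)ethyl]-3-(methoxymethoxy)benzene | COCOc1cc(OCc2ccccc2)cc(OCc2ccccc2)c1[C@H](C)c1cc(OC)c(OCc2ccccc2)c(OC)c1
F7 | step 7 | 1-{4,6-bis(benzyloxy)-3-[(1R)-1-(4-benzyloxy-3,5-dimethoxyphenyl)ethyl]-2-(methoxymethoxy)phenyl}ethan-1-one | CC(=O)c1c(OCc2ccccc2)cc(OCc2ccccc2)c([C@H](C)c2cc(OC)c(OCc3ccccc3)c(OC)c2)c1OCOC
F8 | step 9 | 5,7-bis(benzyloxy)-2-[4-(benzyloxy)-3-methoxyphenyl]-8-[(1R)-1-(4-benzyloxy-3,5-dimethoxyphenyl)ethyl]-4H-chromen-4-one | COc1cc(-c2cc(=O)c3c(OCc4ccccc4)cc(OCc4ccccc4)c([C@H](C)c4cc(OC)c(OCc5ccccc5)c(OC)c4)c3o2)ccc1OCc1ccccc1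
F9 | step 9 | 5,7-bis(benzyloxy)-2-[4-(benzyloxy)-3-methoxyphenyl]-8-[(1R)-1-(4-benzyloxy-3,5-dimethoxyphenyl)ethyl]-2,3-epoxy-2,3-dihydro-4H-chromen-4-one, both epoxide diastereomers | COc1cc(C23OC2C(=O)c2c(OCc4ccccc4)cc(OCc4ccccc4)c([C@H](C)c4cc(OC)c(OCc5ccccc5)c(OC)c4)c2O3)ccc1OCc1ccccc1
A1 | alternative 1 | 5,7-bis(benzyloxy)-2-[4-(benzyloxy)-3-methoxyphenyl]-8-[(1R)-1-(4-benzyloxy-3,5-dimethoxyphenyl)ethyl]-2H-chromene, either configuration at C2 | COc1cc(C2C=Cc3c(OCc4ccccc4)cc(OCc4ccccc4)c([C@H](C)c4cc(OC)c(OCc5ccccc5)c(OC)c4)c3O2)ccc1OCc1ccccc1
A2 | alternative 1 | 1,5-bis(benzyloxy)-2-[(1R)-1-(4-benzyloxy-3,5-dimethoxyphenyl)ethyl]-3-({1-[4-(benzyloxy)-3-methoxyphenyl]prop-2-yn-1-yl}oxy)benzene, either configuration at the propargylic carbon | C#CC(Oc1cc(OCc2ccccc2)cc(OCc2ccccc2)c1[C@H](C)c1cc(OC)c(OCc2ccccc2)c(OC)c1)c1ccc(OCc2ccccc2)c(OC)c1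
A3 | alternative 2 | 5-(benzyloxy)-2-[(1R)-1-(4-benzyloxy-3,5-dimethoxyphenyl)ethyl]-3-(triisopropylsilyloxy)phenol | Oc1cc(OCc2ccccc2)cc(O[Si](C(C)C)(C(C)C)C(C)C)c1[C@H](C)c1cc(OC)c(OCc2ccccc2)c(OC)c1
A4 | alternative 2 | {[(3R)-3-(4-benzyloxy-3,5-dimethoxyphenyl)but-1-yn-1-yl]oxy}tri(propan-2-yl)silane | CC(C)[Si](OC#C[C@H](C)c1cc(OC)c(OCc2ccccc2)c(OC)c1)(C(C)C)C(C)C
A5 | alternative 2 | 3-(benzyloxy)cyclobut-2-en-1-one | O=C1C=C(OCc2ccccc2)C1
A6 | alternative 3 | 5,7-bis(benzyloxy)-2-[4-(benzyloxy)-3-methoxyphenyl]-8-[(1R)-1-(4-benzyloxy-3,5-dimethoxyphenyl)ethyl]-4H-chromen-4-one | COc1cc(-c2cc(=O)c3c(OCc4ccccc4)cc(OCc4ccccc4)c([C@H](C)c4cc(OC)c(OCc5ccccc5)c(OC)c4)c3o2)ccc1OCc1ccccc1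
A7 | alternative 3 | 3,5-bis(benzyloxy)-2-[(1R)-1-(4-benzyloxy-3,5-dimethoxyphenyl)ethyl]-6-(trimethylsilyl)phenyl trifluoromethanesulfonate | C[Si](C)(C)c1c(OCc2ccccc2)cc(OCc2ccccc2)c([C@H](C)c2cc(OC)c(OCc3ccccc3)c(OC)c2)c1OS(=O)(=O)C(F)(F)F
A8 | alternative 3 | 3-[4-(benzyloxy)-3-methoxyphenyl]prop-2-ynoic acid | COc1cc(C#CC(=O)O)ccc1OCc1ccccc1
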